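The eleven-membered ring is numbered C1 (carbinol), C2 (CMe2), C3=C4, C5 (methylidene-bearing), C6, C7, C8=C9(Me), C10, C11. Everything rests on cutting C9(sp2)–C10(sp3). Since C10–C11 flanks the C1 stereocentre, it can enter as a vinyl group made from the lactone carbonyl of (S)-pantolactone, while C9 is stored as an (E)-alkenyl iodide. In one operation, 9-BBN hydroboration and intramolecular B-alkyl Suzuki–Miyaura coupling close the ring, carry the E geometry of C8=C9 over with retention and, after a fluoride finish, deliver the free phenol. The precursor is an acyclic tetraene iodide that already bears the silylated vanillate, built by Horner–Wadsworth–Emmons olefination and Wittig methylenation.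

Key step: step 11

Assumption: starting materials 1, 5, 8 and 12 are taken as commercially available, 8 as the (S) enantiomer. The target carbinol carbon is R, which matches (S)-pantolactone once the CIP ranking of its neighbours changes.

Step 1
Reactants: 1 but-2-yn-1-ol
Product: 3 (2E)-3-iodobut-2-en-1-ol, via alkenylzirconocene alkoxide 2 (not isolated)
Conditions: Cp2Zr(H)Cl (2.5 equiv), THF, rt to 40 °C; then I2, −78 to 0 °C
Reagents that add atoms: iodine, II
Why: Hydrozirconation–iodinolysis: Zr–H adds syn to the alkyne, the excess of Cp2Zr(H)Cl lets zirconium settle on the less hindered methyl-bearing carbon, and iodine replaces zirconium with retention, which should place iodine trans to the CH2OH carbon (E).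

Step 2
Reactants: 3 (2E)-3-iodobut-2-en-1-ol
Product: 4 (2E)-1-bromo-3-iodobut-2-ene
Conditions: PBr3 (0.4 equiv), Et2O, 0 °C
Reagents that add atoms: phosphorus tribromide, BrP(Br)Br
Why: Bromination of a primary allylic alcohol through its phosphite ester (SN2 displacement by bromide) should leave the alkenyl iodide and its geometry untouched.

Step 3
Reactants: 5 dimethyl (2-oxopropyl)phosphonate; 4 (2E)-1-bromo-3-iodobut-2-ene
Product: 7 dimethyl [(5E)-6-iodo-2-oxohept-5-en-1-yl]phosphonate, via phosphonate dianion 6 (not isolated)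
Conditions: NaH, THF, 0 °C; n-BuLi (0.98 equiv), 0 °C; then 4, 0 °C to rt
Reagents that add atoms: none
Why: Gamma-alkylation of a beta-ketophosphonate dianion: the more basic terminal carbanion of 6 should displace the allylic bromide in SN2 fashion, while the alkenyl iodide is inert to this delocalised nucleophile provided no n-BuLi is left over.

Step 4
Reactants: 8 (S)-pantolactone
Product: 9 (3S)-4,4-dimethyloxolane-2,3-diol (lactol, both anomers)
Conditions: iBu2AlH (2.2 equiv), CH2Cl2, −78 °C; aqueous potassium sodium tartrate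
Reagents that add atoms: none
Why: Partial reduction of a lactone with iBu2AlH: the first equivalent is consumed by the free hydroxyl, the second gives an aluminium hemiacetal that holds at −78 °C until work-up, and the stereocentre is not involved.

Step 5
Reactants: 9 (3S)-4,4-dimethyloxolane-2,3-diol
Product: 10 (3R)-2,2-dimethylpent-4-ene-1,3-diol
Conditions: Ph3PCH3Br (3.5 equiv), KOtBu (3.4 equiv), THF, 0 °C to 40 °C
Reagents that add atoms: methyltriphenylphosphonium bromide, C[P+](c1ccccc1)(c1ccccc1)c1ccccc1.[Br-]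
Why: Wittig methylenation of the open hydroxy-aldehyde form of the lactol, in which the adjacent alkoxide disfavours enolisation so that the stereocentre should be kept (the descriptor changes from S to R only because the CIP ranking of the neighbours changes).

Step 6
Reactants: 10 (3R)-2,2-dimethylpent-4-ene-1,3-diol
Product: 11 (3R)-3-hydroxy-2,2-dimethylpent-4-enal
Conditions: TEMPO (10 mol %), PhI(OAc)2 (1.1 equiv), CH2Cl2, rt
Reagents that add atoms: none
Why: Oxoammonium (TEMPO) oxidation prefers the primary over the doubly flanked secondary allylic hydroxyl, stops at the aldehyde in dry CH2Cl2, and the weakly acidic medium gives the quaternary beta-hydroxy aldehyde no chance of retro-aldol cleavage.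

Step 7
Reactants: 12 vanillic acid
Product: 14 4-[(tert-butyldimethylsilyl)oxy]-3-methoxybenzoic acid, via bis-silylated vanillic acid 13 (not isolated)
Conditions: TBSCl (2.5 equiv), imidazole, DMF, rt; then AcOH/THF/H2O, rt
Reagents that add atoms: tert-butyldimethylsilyl chloride, CC(C)(C)[Si](C)(C)Cl
Why: Silylation of phenol and acid followed by selective hydrolysis, since a silyl ester is cleaved by dilute acetic acid far faster than an aryl silyl ether.

Step 8
Reactants: 14 4-[(tert-butyldimethylsilyl)oxy]-3-methoxybenzoic acid; 11 (3R)-3-hydroxy-2,2-dimethylpent-4-enal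
Product: 16 (3R)-4,4-dimethyl-5-oxopent-1-en-3-yl 4-[(tert-butyldimethylsilyl)oxy]-3-methoxybenzoate, via acid chloride 15 (not isolated)
Conditions: (COCl)2, cat. DMF, CH2Cl2, 0 °C to rt, concentrate; then 11, Et3N, DMAP, CH2Cl2, 0 to 35 °C
Reagents that add atoms: none
Why: Acid chloride formation and DMAP-catalysed acylation of the hindered secondary hydroxyl, which leaves the C–O bond and hence the R configuration intact, while the amine bases are too weak to form the alkoxide that retro-aldol cleavage would need.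

Step 9
Reactants: 16 (3R)-4,4-dimethyl-5-oxopent-1-en-3-yl 4-[(tert-butyldimethylsilyl)oxy]-3-methoxybenzoate; 7 dimethyl [(5E)-6-iodo-2-oxohept-5-en-1-yl]phosphonate
Product: 17 (3R,5E,10E)-11-iodo-4,4-dimethyl-7-oxododeca-1,5,10-trien-3-yl 4-[(tert-butyldimethylsilyl)oxy]-3-methoxybenzoate
Conditions: LiCl, iPr2NEt, MeCN, rt to 40 °C
Reagents that add atoms: none
Why: Horner–Wadsworth–Emmons olefination under Masamune–Roush conditions: the lithium-chelated ketophosphonate is deprotonated by the amine, adds reversibly to the non-enolisable aldehyde and should collapse to the E enone, with ester, aryl silyl ether and alkenyl iodide all inert to the mild base.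

Step 10
Reactants: 17 (3R,5E,10E)-11-iodo-4,4-dimethyl-7-oxododeca-1,5,10-trien-3-yl 4-[(tert-butyldimethylsilyl)oxy]-3-methoxybenzoate
Product: 18 (3R,5E,10E)-11-iodo-4,4-dimethyl-7-methylidenedodeca-1,5,10-trien-3-yl 4-[(tert-butyldimethylsilyl)oxy]-3-methoxybenzoate
Conditions: Ph3PCH3Br (1.6 equiv), KN(SiMe3)2 (1.5 equiv), THF, −78 to 0 °C
Reagents that add atoms: methyltriphenylphosphonium bromide, C[P+](c1ccccc1)(c1ccccc1)c1ccccc1.[Br-]
Why: Wittig methylenation: the unstabilised ylide should add 1,2 to the enone carbonyl at low temperature faster than it attacks the electron-rich, hindered aroate, turning the ketone into the methylidene of the 2-substituted diene without touching the E alkenes.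

Step 11
Reactants: 18 (3R,5E,10E)-11-iodo-4,4-dimethyl-7-methylidenedodeca-1,5,10-trien-3-yl 4-[(tert-butyldimethylsilyl)oxy]-3-methoxybenzoate
Product: 21 (1R,3E,8E)-2,2,9-trimethyl-5-methylidenecycloundeca-3,8-dien-1-yl 4-hydroxy-3-methoxybenzoate (target), via B-alkyl-9-BBN adduct 19 (not isolated), via macrocyclic aryl silyl ether 20 (not isolated)
Conditions: 9-BBN-H (1.6 equiv), THF, 0 °C to rt, then H2O; syringe-pump addition to Pd(dppf)Cl2 (15 mol %), AsPh3, Cs2CO3, DMF/THF/H2O, 50 °C, about 2 mM; then Bu4NF, rt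
Reagents that add atoms: none
Why: 9-BBN adds anti-Markovnikov to C10=C11, the only isolated monosubstituted alkene, because the conjugated C3=C4–C5=CH2 diene and the iodine-bearing trisubstituted C8=C9 alkene react much more slowly with this bulky borane, which puts boron on C10 and leaves C1 untouched. Zerovalent palladium inserts into the C9–I bond with retention, the hydroxyborate formed in the carbonate medium transfers C10 to palladium, and reductive elimination from the twelve-membered palladacycle forms C9–C10; the closest known reaction type is the intramolecular B-alkyl Suzuki–Miyaura macrocyclisation of (E)-2-iodoalk-2-enes. The single ring closed is the eleven-membered carbocycle, closed end to end (sp3 C10 onto sp2 C9) with C8=C9 endocyclic and E. No stereocentre is created: C1 (R) comes from 8, and the alkene geometries come from steps 1 and 9. Ring closure must beat dimerisation and Heck-type insertion: slow addition keeps 19 near millimolar, the C2 gem-dimethyl group and the two E alkenes pre-fold the chain, and palladium on C9 stands trans to the C7 chain, so it cannot reach the nearby diene through a small ring. The aryl silyl ether is labile in Cs2CO3/DMF/H2O anyway, so Bu4NF is added at the end to complete its removal, and it does not matter whether silicon leaves before or after ring closure.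

Compound list
1 | but-2-yn-1-ol | CC#CCO | starting material
2 | (E)-alkenylzirconocene alkoxide, Cp2(Cl)Zr on C3 and on the oxygen of but-2-en-1-ol | C/C([Zr](Cl)(C1C=CC=C1)C1C=CC=C1)=C\CO[Zr](Cl)(C1C=CC=C1)C1C=CC=C1 | intermediate
3 | (2E)-3-iodobut-2-en-1-ol | C/C(I)=C\CO | intermediate
4 | (2E)-1-bromo-3-iodobut-2-ene | C/C(I)=C\CBr | intermediate
5 | dimethyl (2-oxopropyl)phosphonate | COP(=O)(OC)CC(C)=O | starting material
6 | sodium lithium dianion of 5 (carbanions at C1 and C3) | [Na+].[Li+].COP(=O)(OC)[CH-]C(=O)[CH2-] | intermediate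
7 | dimethyl [(5E)-6-iodo-2-oxohept-5-en-1-yl]phosphonate | COP(=O)(OC)CC(=O)CC/C=C(\C)I | intermediate
8 | (S)-pantolactone, (3S)-3-hydroxy-4,4-dimethyloxolan-2-one | CC1(C)COC(=O)[C@H]1O | starting material
9 | (3S)-4,4-dimethyloxolane-2,3-diol (lactol, both anomers) | CC1(C)COC(O)[C@H]1O | intermediate
10 | (3R)-2,2-dimethylpent-4-ene-1,3-diol | OCC(C)(C)[C@H](O)C=C | intermediate
11 | (3R)-3-hydroxy-2,2-dimethylpent-4-enal | O=CC(C)(C)[C@H](O)C=C | intermediate
12 | vanillic acid, 4-hydroxy-3-methoxybenzoic acid | COc1cc(C(=O)O)ccc1O | starting material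
13 | tert-butyldimethylsilyl 4-[(tert-butyldimethylsilyl)oxy]-3-methoxybenzoate | COc1cc(C(=O)O[Si](C)(C)C(C)(C)C)ccc1O[Si](C)(C)C(C)(C)C | intermediate
14 | 4-[(tert-butyldimethylsilyl)oxy]-3-methoxybenzoic acid | COc1cc(C(=O)O)ccc1O[Si](C)(C)C(C)(C)C | intermediate
15 | 4-[(tert-butyldimethylsilyl)oxy]-3-methoxybenzoyl chloride | COc1cc(C(=O)Cl)ccc1O[Si](C)(C)C(C)(C)C | intermediate
16 | (3R)-4,4-dimethyl-5-oxopent-1-en-3-yl 4-[(tert-butyldimethylsilyl)oxy]-3-methoxybenzoate | O=CC(C)(C)[C@H](OC(=O)c1ccc(O[Si](C)(C)C(C)(C)C)c(OC)c1)C=C | intermediate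
17 | (3R,5E,10E)-11-iodo-4,4-dimethyl-7-oxododeca-1,5,10-trien-3-yl 4-[(tert-butyldimethylsilyl)oxy]-3-methoxybenzoate | C/C(I)=C\CCC(=O)/C=C/C(C)(C)[C@H](OC(=O)c1ccc(O[Si](C)(C)C(C)(C)C)c(OC)c1)C=C | intermediate
18 | (3R,5E,10E)-11-iodo-4,4-dimethyl-7-methylidenedodeca-1,5,10-trien-3-yl 4-[(tert-butyldimethylsilyl)oxy]-3-methoxybenzoate | C/C(I)=C\CCC(=C)/C=C/C(C)(C)[C@H](OC(=O)c1ccc(O[Si](C)(C)C(C)(C)C)c(OC)c1)C=C | intermediate
19 | (3R,5E,10E)-1-(9-borabicyclo[3.3.1]nonan-9-yl)-11-iodo-4,4-dimethyl-7-methylidenedodeca-5,10-dien-3-yl 4-[(tert-butyldimethylsilyl)oxy]-3-methoxybenzoate | C/C(I)=C\CCC(=C)/C=C/C(C)(C)[C@H](OC(=O)c1ccc(O[Si](C)(C)C(C)(C)C)c(OC)c1)CCB1C2CCCC1CCC2 | intermediate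
20 | (1R,3E,8E)-2,2,9-trimethyl-5-methylidenecycloundeca-3,8-dien-1-yl 4-[(tert-butyldimethylsilyl)oxy]-3-methoxybenzoate | C=C1/C=C/C(C)(C)[C@H](OC(=O)c2ccc(O[Si](C)(C)C(C)(C)C)c(OC)c2)CC/C(C)=C/CC1 | intermediate
21 | (1R,3E,8E)-2,2,9-trimethyl-5-methylidenecycloundeca-3,8-dien-1-yl 4-hydroxy-3-methoxybenzoate | C=C1/C=C/C(C)(C)[C@H](OC(=O)c2ccc(O)c(OC)c2)CC/C(C)=C/CC1 | target

Total step count: 11. Longest linear sequence: 7 steps (4, 5, 6, 8, 9, 10, 11, from 8).

Steps most likely to fail

Step 11. Hydroboration may stray onto the terminal CH2 of the diene, or intermolecular coupling may outrun ring closure. The fallback sets out from 17 and comes back at 21. It forms the same C9–C10 bond before the diene exists.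
- Luche reduction of 17 (NaBH4, CeCl3·7H2O, MeOH) gives the acyclic allylic alcohol F1, epimeric at the new carbinol carbon. Its vinyl group is the only alkene open to 9-BBN.
- Two equivalents of 9-BBN-H give the O,C-bis(9-BBN) adduct F2.
- The same palladium closure gives the macrocyclic allylic alcohol silyl ether F3, and Bu4NF then gives the macrocyclic allylic alcohol phenol F4.
- MnO2 oxidises F4 to the macrocyclic enone F5.
- Excess Ph3P=CH2 (one equivalent is spent on the phenol) methylenates F5 to 21.

Step 8. The beta-hydroxy aldehyde may fragment by retro-aldol cleavage or self-acetalise while acylation of the hindered hydroxyl lags. The fallback sets out from 10 and comes back at 16. It postpones the aldehyde until the ester is in place.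
- TBSCl and imidazole silylate only the primary hydroxyl of 10 to give the primary silyl ether F6.
- Acid chloride 15 with Et3N and DMAP, now free to be heated, gives the doubly silylated ester F7.
- Camphorsulfonic acid in MeOH at 0 °C removes the alkyl silyl ether and spares the aryl silyl ether, giving the hydroxy ester F8.
- Dess–Martin periodinane oxidises F8 to 16.

Step 9. The stabilised phosphonate anion may add too slowly to the neopentyl aldehyde, so that silyl loss or decomposition intervenes. The fallback sets out from 4 and comes back at 18, bypassing 7 and 17. It uses a more nucleophilic allylic phosphonate that already carries the methylidene.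
- 2-Methylprop-2-en-1-ol, doubly lithiated with n-BuLi and TMEDA, is alkylated by 4 to give the methylidene alcohol F9.
- PBr3 gives the allylic bromide F10.
- A Michaelis–Arbuzov reaction with P(OEt)3 gives the allylic phosphonate F11.
- Deprotonation with LiN(SiMe3)2 and addition to 16 should give the E diene 18 directly.

Further compounds
F1 | step 11 | (3R,5E,10E)-7-hydroxy-11-iodo-4,4-dimethyldodeca-1,5,10-trien-3-yl 4-[(tert-butyldimethylsilyl)oxy]-3-methoxybenzoate (C7 epimers) | C/C(I)=C\CCC(O)/C=C/C(C)(C)[C@H](OC(=O)c1ccc(O[Si](C)(C)C(C)(C)C)c(OC)c1)C=C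
F2 | step 11 | O,C-bis(9-BBN) adduct of F1 | C/C(I)=C\CCC(OB1C2CCCC1CCC2)/C=C/C(C)(C)[C@H](OC(=O)c1ccc(O[Si](C)(C)C(C)(C)C)c(OC)c1)CCB1C2CCCC1CCC2
F3 | step 11 | (1R,3E,8E)-5-hydroxy-2,2,9-trimethylcycloundeca-3,8-dien-1-yl 4-[(tert-butyldimethylsilyl)oxy]-3-methoxybenzoate (C5 epimers) | OC1/C=C/C(C)(C)[C@H](OC(=O)c2ccc(O[Si](C)(C)C(C)(C)C)c(OC)c2)CC/C(C)=C/CC1
F4 | step 11 | (1R,3E,8E)-5-hydroxy-2,2,9-trimethylcycloundeca-3,8-dien-1-yl 4-hydroxy-3-methoxybenzoate (C5 epimers) | OC1/C=C/C(C)(C)[C@H](OC(=O)c2ccc(O)c(OC)c2)CC/C(C)=C/CC1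
F5 | step 11 | (1R,3E,8E)-2,2,9-trimethyl-5-oxocycloundeca-3,8-dien-1-yl 4-hydroxy-3-methoxybenzoate | O=C1/C=C/C(C)(C)[C@H](OC(=O)c2ccc(O)c(OC)c2)CC/C(C)=C/CC1
F6 | step 8 | (3R)-5-[(tert-butyldimethylsilyl)oxy]-4,4-dimethylpent-1-en-3-ol | CC(C)(C)[Si](C)(C)OCC(C)(C)[C@H](O)C=C
F7 | step 8 | (3R)-5-[(tert-butyldimethylsilyl)oxy]-4,4-dimethylpent-1-en-3-yl 4-[(tert-butyldimethylsilyl)oxy]-3-methoxybenzoate | CC(C)(C)[Si](C)(C)OCC(C)(C)[C@H](OC(=O)c1ccc(O[Si](C)(C)C(C)(C)C)c(OC)c1)C=C
F8 | step 8 | (3R)-5-hydroxy-4,4-dimethylpent-1-en-3-yl 4-[(tert-butyldimethylsilyl)oxy]-3-methoxybenzoate | OCC(C)(C)[C@H](OC(=O)c1ccc(O[Si](C)(C)C(C)(C)C)c(OC)c1)C=C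
F9 | step 9 | (5E)-6-iodo-2-methylidenehept-5-en-1-ol | C=C(CO)CC/C=C(\C)I
F10 | step 9 | (2E)-6-(bromomethyl)-2-iodohepta-2,6-diene | C=C(CBr)CC/C=C(\C)I
F11 | step 9 | diethyl [(5E)-6-iodo-2-methylidenehept-5-en-1-yl]phosphonate | C=C(CP(=O)(OCC)OCC)CC/C=C(\C)I
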